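**Retrosynthetic overview**
1. The C15–O ester is made last, from ent-labda-7,13E-diene-3,15-diol (22) and an O-silylated 30-hydroxytriacontanoic acid (28), itself assembled from two C15 halves by copper-catalysed Grignard coupling.
2. Side chain: C13=C14 (E), C15 and C16 come from zirconium-catalysed carboalumination/hydroxymethylation of a terminal alkyne. C9–C11 comes from 1,2-addition to a C9 enone, followed by palladium/formate allylic hydrogenolysis that sets C9–H and keeps C7=C8.
3. Ring A: a one-pot Michael/Michael/Dieckmann annulation of methyl isobutyrate (C3, C4, C18, C19), an (S)-carvone-derived enone (ring B, C20, C17) and methyl acrylate (C1, C2) forms C4–C5, C10–C1 and C2–C3. The carvone isopropenyl group (on C7) steers C5 and C10 and is then excised to the C7=C8 enone.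
4. Enabling feature: in ring A the oxygen-bearing C3 and the gem-dimethyl carbon C4 are an isobutyrate unit, and C2 can carry a removable ester. The ring-fusion pair C5/C10(CH3) plus C9 is the β/α/carbonyl triad of a 2-methylcyclohexenone hidden in ring B (1,5-relation C3/C9).
5. Ring order: ring B comes from the chiral pool; ring A is annulated onto it in step 2.

Key step: step 2

Remark: labdane numbering is used for all bicyclic compounds (ring A = C1–C5, C10; ring B = C5–C10; C17 on C8, C18/C19 on C4, C20 on C10). The target is the ent-labdane (3R,5S,9R,10S,13E); centres that are later erased (C2, C8, C7) are carried without control.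

**Step 1**
Reactants: 1 (S)-(+)-carvone
Product: 2 (5S)-6-methylcarvone [(5S)-2,6-dimethyl-5-(prop-1-en-2-yl)cyclohex-2-en-1-one; carvone C6 = labdane C8; both epimers]
Conditions: LDA, THF, −78 °C; MeI, −78 → 0 °C
Reagents that add atoms: iodomethane CI
Why: Kinetic deprotonation at the only sp3 α-carbon and enolate alkylation install C17; the new centre (methyl mainly trans to isopropenyl) becomes sp2 in step 4, so its configuration does not matter.

**Step 2**
Reactants: 3 methyl isobutyrate; 2 (5S)-6-methylcarvone; 4 methyl acrylate
Product: 8 trans-decalin β-keto ester (methyl 3,9-dioxo-7-isopropenyl-4,4,8,10-tetramethyldecalin-2-carboxylate; C5–H anti to C10–CH3; C7 isopropenyl anti to the C5–C4 bond; C2/C8 epimers), via lithium ester enolate 5 (not isolated), via C9 lithium enolate 6 (not isolated), via C2 ester enolate 7 (not isolated)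
Conditions: LDA, THF, −78 °C, 3; then 2, DMPU, −78 → −30 °C; then 4 (1 equiv), −78 → 25 °C; 1 M HCl, 0 °C
Reagents that add atoms: none
Why: The α,α-disubstituted ester enolate 5 adds 1,4 to the enone (C4–C5), the regiodefined C9/C10 enolate 6 adds to methyl acrylate (C10–C1), and ester enolate 7 acylates itself on the isobutyrate ester (C2–C3), the acidic β-keto ester product pulling the sequence forward. The closest known type is the sequential Michael/Michael/Dieckmann three-component annulation, combined with conjugate addition–enolate trapping on carvone. Ring A closes by a 6-(enolexo)-exo-trig Dieckmann condensation; ring B is already present. C5 is set by axial attack on the half-chair enone anti to the C7 isopropenyl group; C10 is set because the acrylate approaches enolate 6 anti to the bulky C5 substituent (held axial by allylic 1,2-strain with the C10 methyl), so C1 and C4 end trans on ring B and only the trans-fused decalin can close. The step needs 1,4- over 1,2-addition (secured by the α,α-disubstituted enolate, the α-methyl enone and DMPU), trapping of 6 at C10 before proton exchange to C8 (regiospecific generation, low temperature, tertiary C8–H) and ring closure ahead of acrylate oligomerisation (one equivalent of acrylate, only a six-membered closure available).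

**Step 3**
Reactants: 8 trans-decalin β-keto ester
Product: 9 3,9-diketone (7-isopropenyl-4,4,8,10-tetramethyl-trans-decalin-3,9-dione; C8 epimers)
Conditions: LiCl, DMSO, H2O, 150 °C
Reagents that add atoms: none
Why: Krapcho dealkoxycarbonylation removes the activating ester from C2 (chloride demethylates, the β-keto carboxylate loses CO2), erasing the C2 centre; C10 is quaternary, so neither Michael bond can revert.

**Step 4**
Reactants: 9 3,9-diketone
Product: 12 enedione (4,4,8,10-tetramethyl-trans-octal-7-ene-3,9-dione; C7=C8 conjugated to C9=O), via methoxy hydroperoxide 10 (not isolated), via C7 acetate 11 (not isolated)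
Conditions: O3, NaHCO3, CH2Cl2/MeOH, −78 °C; Ac2O, Et3N, DMAP (cat.), 0 → 25 °C; DBU, 40 °C
Reagents that add atoms: none
Why: Ozone cleaves the only C=C bond, the carbonyl oxide is trapped by methanol as 10, its peracetate undergoes Criegee rearrangement (C7 migrates to oxygen with retention) to acetate 11, and E1cB loss of acetate β to the C9 ketone gives the conjugated C7=C8 enone, which erases C7 and C8 as stereocentres.

**Step 5**
Reactants: 12 enedione
Product: 13 3-hydroxy enone (equatorial C3–OH cis to C10–CH3; C9 enone untouched)
Conditions: NaBH4, MeOH/CH2Cl2, −78 → −40 °C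
Reagents that add atoms: none
Why: Borohydride should reduce the saturated C3 ketone faster than the conjugated, more hindered C9 enone, and axial hydride delivery anti to the axial C4 and C10 methyl groups sets the equatorial C3 alcohol, as is usual for 3-oxo-4,4-dimethyl trans-decalins.

**Step 6**
Reactants: 13 3-hydroxy enone; 14 (4-bromobut-1-yn-1-yl)trimethylsilane
Product: 17 bis(methyl carbonate) (C3–OCO2Me; C9 bears OCO2Me syn to C10–CH3 plus the 4-trimethylsilylbut-3-ynyl chain anti to it; C7=C8), via Grignard reagent 15 (not isolated), via dialkoxide 16 (not isolated)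
Conditions: 14, Mg, THF, 25 °C; 13 (0.33 equiv), THF, −78 → 0 °C; ClCO2Me, −78 → 25 °C
Reagents that add atoms: methyl chloroformate COC(=O)Cl
Why: Grignard 1,2-addition to the α-methyl enone (one equivalent is spent on the C3–OH) should occur on the face anti to the axial C10 methyl, placing C11 anti and the C9 oxygen syn to C10–CH3, and both alkoxides are acylated in the same flask (an unacylated C3–OH would converge again in step 8).

**Step 7**
Reactants: 17 bis(methyl carbonate)
Product: 18 C3 methyl carbonate of the silyl alkyne (C9–H anti to C10–CH3; side chain equatorial; C7=C8)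
Conditions: Pd(OAc)2 (5 mol %), n-Bu3P (5 mol %), HCO2H, Et3N, THF, 25–40 °C
Reagents that add atoms: none
Why: Palladium-catalysed formate hydrogenolysis of the allylic carbonate: zerovalent palladium ionises the tertiary carbonate with inversion, formate gives a hydridopalladium allyl, and the hydride passes from the metal to the more substituted terminus C9 on the face opposite the former C–O bond, which sets C9 and leaves the less substituted C7=C8 olefin.

**Step 8**
Reactants: 18 C3 methyl carbonate of the silyl alkyne
Product: 19 terminal alkyne alcohol (15,16-dinor-ent-labd-7-en-13-yn-3-ol; free C3–OH; C9 but-3-ynyl)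
Conditions: K2CO3, MeOH, 25 °C
Reagents that add atoms: none
Why: Base-catalysed methanolysis removes the alkynyl silane and the C3 carbonate in one operation without touching a stereocentre.

**Step 9**
Reactants: 19 terminal alkyne alcohol
Product: 22 ent-labda-7,13E-diene-3,15-diol [(3R,5S,9R,10S)], via alkenylalane 20 (not isolated), via lithium alanate 21 (not isolated)
Conditions: Me3Al, Cp2ZrCl2 (25 mol %), CH2Cl2, 0 → 25 °C; n-BuLi, THF, −78 °C; (CH2O)n, −78 → 25 °C; aq. Rochelle salt
Reagents that add atoms: trimethylaluminium C[Al](C)C; formaldehyde (from paraformaldehyde) C=O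
Why: Zirconium-catalysed carboalumination adds CH3 and Al syn across the terminal alkyne (methyl to C13), and the alanate is hydroxymethylated with retention, which fixes the 13E geometry while the C3–OH travels as its aluminium alkoxide.

**Step 10**
Reactants: 23 15-bromopentadecanoic acid
Product: 24 15-bromopentadecan-1-ol
Conditions: BH3·THF, THF, 0 → 25 °C
Reagents that add atoms: none
Why: Borane reduces the carboxylic acid chemoselectively and leaves the primary bromide intact.

**Step 11**
Reactants: 24 15-bromopentadecan-1-ol
Product: 25 (15-bromopentadecyloxy)(tert-butyl)dimethylsilane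
Conditions: TBSCl, imidazole, DMF, 25 °C
Reagents that add atoms: tert-butyldimethylsilyl chloride CC(C)(C)[Si](C)(C)Cl
Why: Standard silylation of a primary alcohol gives a group that survives Grignard formation and the esterification.

**Step 12**
Reactants: 25 (15-bromopentadecyloxy)(tert-butyl)dimethylsilane; 23 15-bromopentadecanoic acid
Product: 28 30-(tert-butyldimethylsilyloxy)triacontanoic acid, via Grignard reagent 26 (not isolated), via magnesium carboxylate 27 (not isolated)
Conditions: 25, Mg, THF, 45 °C; 23, MeMgCl (1 equiv), THF, −20 °C; Li2CuCl4 (3 mol %), THF, −20 → 0 °C; 1 M HCl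
Reagents that add atoms: none
Why: Copper-catalysed coupling of a primary alkyl Grignard reagent with a primary alkyl bromide joins the two C15 halves, the acid being masked as its magnesium carboxylate, which is inert to the Grignard reagent at low temperature.

**Step 13**
Reactants: 22 ent-labda-7,13E-diene-3,15-diol; 28 30-(tert-butyldimethylsilyloxy)triacontanoic acid
Product: 29 15-O-[30-(tert-butyldimethylsilyloxy)triacontanoyl] ester of 22 (C3–OH free)
Conditions: DCC, DMAP (10 mol %), CH2Cl2, 0 → 25 °C
Reagents that add atoms: none
Why: Steglich esterification should acylate only the primary allylic C15–OH, because the secondary C3–OH is shielded by the C4 gem-dimethyl group.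

**Step 14**
Reactants: 29 silyl-protected ester
Product: 30 target CNP0303636.1 [(3R,5S,9R,10S,13E)-3-hydroxylabda-7,13-dien-15-yl 30-hydroxytriacontanoate]
Conditions: HF·pyridine, THF, 0 → 25 °C
Reagents that add atoms: none
Why: Fluoride cleaves the primary silyl ether under mildly acidic conditions that leave the allylic ester, both trisubstituted olefins and all stereocentres untouched.

**Compound list**
1 | (S)-(+)-carvone, (5S)-2-methyl-5-(prop-1-en-2-yl)cyclohex-2-en-1-one | O=C1C[C@@H](C(C)=C)CC=C1C | starting material
2 | (5S)-2,6-dimethyl-5-(prop-1-en-2-yl)cyclohex-2-en-1-one (6-methylcarvone, C6 epimers) | O=C1C(C)[C@@H](C(C)=C)CC=C1C | intermediate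
3 | methyl isobutyrate | COC(=O)C(C)C | starting material
4 | methyl acrylate | C=CC(=O)OC | starting material
5 | lithium enolate of methyl isobutyrate | [Li]OC(OC)=C(C)C | intermediate
6 | lithium C9/C10 enolate of the first Michael adduct (C5 substituent trans to C7 isopropenyl) | CC1[C@@H](C(C)=C)C[C@H](C(C)(C)C(=O)OC)C(C)=C1O[Li] | intermediate
7 | lithium ester enolate of the second Michael adduct (C10 quaternary, C1 trans to C4) | CC1[C@@H](C(C)=C)C[C@H](C(C)(C)C(=O)OC)[C@@](C)(CC=C(OC)O[Li])C1=O | intermediate
8 | methyl 3,9-dioxo-7-isopropenyl-4,4,8,10-tetramethyl-trans-decalin-2-carboxylate (C2/C8 epimers) | CC1[C@@H](C(C)=C)C[C@@H]2C(C)(C)C(=O)C(C(=O)OC)C[C@@]2(C)C1=O | intermediate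
9 | 7-isopropenyl-4,4,8,10-tetramethyl-trans-decalin-3,9-dione (C8 epimers) | CC1[C@@H](C(C)=C)C[C@@H]2C(C)(C)C(=O)CC[C@@]2(C)C1=O | intermediate
10 | C7 (2-hydroperoxy-2-methoxyprop-2-yl) diketone | CC1[C@@H](C(C)(OC)OO)C[C@@H]2C(C)(C)C(=O)CC[C@@]2(C)C1=O | intermediate
11 | C7 acetoxy diketone (C–O with retention) | CC1[C@@H](OC(C)=O)C[C@@H]2C(C)(C)C(=O)CC[C@@]2(C)C1=O | intermediate
12 | 4,4,8,10-tetramethyl-trans-octal-7-ene-3,9-dione | CC1=CC[C@@H]2C(C)(C)C(=O)CC[C@@]2(C)C1=O | intermediate
13 | 3-hydroxy-4,4,8,10-tetramethyl-trans-octal-7-en-9-one (C3–OH equatorial) | CC1=CC[C@@H]2C(C)(C)[C@H](O)CC[C@@]2(C)C1=O | intermediate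
14 | (4-bromobut-1-yn-1-yl)trimethylsilane | C[Si](C)(C)C#CCCBr | starting material
15 | [4-(trimethylsilyl)but-3-yn-1-yl]magnesium bromide | C[Si](C)(C)C#CCC[Mg]Br | intermediate
16 | bis(bromomagnesium) C3,C9-dialkoxide of the 1,2-adduct | CC1=CC[C@@H]2C(C)(C)[C@H](O[Mg]Br)CC[C@@]2(C)[C@]1(CCC#C[Si](C)(C)C)O[Mg]Br | intermediate
17 | C3,C9-bis(methyl carbonate), C9 chain anti to C10–CH3 | CC1=CC[C@@H]2C(C)(C)[C@H](OC(=O)OC)CC[C@@]2(C)[C@]1(CCC#C[Si](C)(C)C)OC(=O)OC | intermediate
18 | C3 methyl carbonate of 14-(trimethylsilyl)-15,16-dinor-ent-labd-7-en-13-yn-3-ol | CC1=CC[C@@H]2C(C)(C)[C@H](OC(=O)OC)CC[C@@]2(C)[C@@H]1CCC#C[Si](C)(C)C | intermediate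
19 | 15,16-dinor-ent-labd-7-en-13-yn-3-ol | CC1=CC[C@@H]2C(C)(C)[C@H](O)CC[C@@]2(C)[C@@H]1CCC#C | intermediate
20 | (E)-alkenyldimethylalane, C3–O–AlMe2 | CC1=CC[C@@H]2C(C)(C)[C@H](O[Al](C)C)CC[C@@]2(C)[C@@H]1CC/C(C)=C/[Al](C)C | intermediate
21 | lithium butyl(alkenyl)dimethylalanate | [Li+].CC1=CC[C@@H]2C(C)(C)[C@H](O[Al](C)C)CC[C@@]2(C)[C@@H]1CC/C(C)=C/[Al-](C)(C)CCCC | intermediate
22 | ent-labda-7,13E-diene-3,15-diol, (3R,5S,9R,10S) | CC1=CC[C@@H]2C(C)(C)[C@H](O)CC[C@@]2(C)[C@@H]1CC/C(C)=C/CO | intermediate
23 | 15-bromopentadecanoic acid | OC(=O)CCCCCCCCCCCCCCBr | starting material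
24 | 15-bromopentadecan-1-ol | OCCCCCCCCCCCCCCCBr | intermediate
25 | (15-bromopentadecyloxy)(tert-butyl)dimethylsilane | CC(C)(C)[Si](C)(C)OCCCCCCCCCCCCCCCBr | intermediate
26 | [15-(tert-butyldimethylsilyloxy)pentadecyl]magnesium bromide | CC(C)(C)[Si](C)(C)OCCCCCCCCCCCCCCC[Mg]Br | intermediate
27 | chloromagnesium 15-bromopentadecanoate | BrCCCCCCCCCCCCCCC(=O)O[Mg]Cl | intermediate
28 | 30-(tert-butyldimethylsilyloxy)triacontanoic acid | CC(C)(C)[Si](C)(C)OCCCCCCCCCCCCCCCCCCCCCCCCCCCCCC(=O)O | intermediate
29 | (3R,5S,9R,10S,13E)-3-hydroxylabda-7,13-dien-15-yl 30-(tert-butyldimethylsilyloxy)triacontanoate | CC1=CC[C@@H]2C(C)(C)[C@H](O)CC[C@@]2(C)[C@@H]1CC/C(C)=C/COC(=O)CCCCCCCCCCCCCCCCCCCCCCCCCCCCCO[Si](C)(C)C(C)(C)C | intermediate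
30 | CNP0303636.1, (3R,5S,9R,10S,13E)-3-hydroxylabda-7,13-dien-15-yl 30-hydroxytriacontanoate | CC1=CC[C@@H]2C(C)(C)[C@H](O)CC[C@@]2(C)[C@@H]1CC/C(C)=C/COC(=O)CCCCCCCCCCCCCCCCCCCCCCCCCCCCCO | target

**Step count**
Total: 14 steps. Longest linear sequence: 11 steps (steps 1–9, 13, 14); steps 10–12 form the convergent acid branch.

**Steps most likely to fail**

Step 2. The ester enolate may add 1,2 to the enone or merely transfer a proton. Enolate 6 may exchange to the C8 enolate before it is trapped. Acrylate oligomerisation may outrun the slow Dieckmann closure onto the neopentyl-type ester. The fallback separates the three events and sets out from 2. A Mukaiyama–Michael addition of commercial 1-methoxy-2-methyl-1-(trimethylsilyloxy)propene (TMSOTf cat., CH2Cl2, −78 °C) should give the regiodefined trimethylsilyl enol ether F1 with the same anti selectivity. MeLi (THF, 0 °C) would then release enolate 6 free of amine and ester enolate, and methyl acrylate at −78 °C with a cold quench should give the keto diester F2. KOtBu in THF would close ring A under equilibrating conditions, and the route is rejoined at 8.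

Step 7. Hydride may be delivered to the less substituted allyl terminus C7, or the allyl complex may lose a β-hydrogen, giving the C8=C9 isomer or dienes. Upstream, acylation of the congested tertiary alkoxide in step 6 may be incomplete. The fallback sets out from 13. Addition of 15 with an aqueous quench should give the diol F3. Catalytic Ph3SiOReO3 (Et2O, −50 → 0 °C) should move the hydroxyl suprafacially to C7, giving the secondary allylic alcohol F4 with a tetrasubstituted C8=C9 bond. o-Nitrobenzenesulfonylhydrazide, PPh3 and diethyl azodicarboxylate (THF, −30 → 25 °C) would invert C7 to a monoalkyl diazene, whose sigmatropic loss of nitrogen places hydrogen on C9 on the face opposite the original C7 oxygen and restores C7=C8, giving the silyl alkyne alcohol F5. K2CO3 in methanol then rejoins the route at 19.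

Step 4. The Criegee rearrangement may stall, with the hydroperoxide instead being reduced to the 7-acetyl compound or the peroxide over-oxidising. The fallback sets out from 9 and uses a radical fragmentation: ozonolysis in methanol to 10 as before, then FeSO4·7H2O and Cu(OAc)2 (MeOH, −20 → 25 °C). Divalent iron reduces the hydroperoxide to an alkoxy radical, β-scission expels methyl acetate, and divalent copper oxidises the C7 radical to the olefin. A short DBU treatment would bring any C6=C7 isomer into conjugation, and the route is rejoined at 12 without a new compound.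

**Further compounds**
F1 | step 2 | trimethylsilyl enol ether of the first Michael adduct (C9–OSiMe3, C9=C10; C5 substituent trans to C7 isopropenyl) | CC1[C@@H](C(C)=C)C[C@H](C(C)(C)C(=O)OC)C(C)=C1O[Si](C)(C)C
F2 | step 2 | keto diester (C10 quaternary with methyl and 2-methoxycarbonylethyl; C5 bearing C(CH3)2CO2Me) | CC1[C@@H](C(C)=C)C[C@H](C(C)(C)C(=O)OC)[C@@](C)(CCC(=O)OC)C1=O
F3 | step 7 | C3,C9-diol (tertiary C9–OH syn to C10–CH3, silylbutynyl chain anti; C7=C8) | CC1=CC[C@@H]2C(C)(C)[C@H](O)CC[C@@]2(C)[C@]1(CCC#C[Si](C)(C)C)O
F4 | step 7 | transposed C3,C7-diol (secondary C7–OH syn to C10–CH3; C8=C9 bearing the silylbutynyl chain) | CC1=C(CCC#C[Si](C)(C)C)[C@]2(C)CC[C@@H](O)C(C)(C)[C@H]2C[C@H]1O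
F5 | step 7 | 14-(trimethylsilyl)-15,16-dinor-ent-labd-7-en-13-yn-3-ol | CC1=CC[C@@H]2C(C)(C)[C@H](O)CC[C@@]2(C)[C@@H]1CCC#C[Si](C)(C)C
F0 | step 4 | none | none
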